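Take the closed, stirred vessel, charged with a racemate, and follow one number through it.

common to all: left-handed substrate 20 mM; right-handed substrate 20 mM
- violet: reagent 30 mM; precatalyst 5.1 µM; run made earlier
- green: reagent 30 mM; precatalyst 35 µM; run made earlier
- theta: reagent 30.0 mM; precatalyst 40 µM; time 25 h
- alpha: reagent 30.0 mM; precatalyst 10 µM; time 25 h

- violet (time / h: right-handed substrate / %, left-handed substrate / %, left-handed product / %): 2.00: 49.0, 50.6, 0; 3.00: 49.5, 48.8, 1.1; 5.00: 52.6, 48.6, 0.8; 8.00: 49.7, 46.6, 2.8; 10.0: 48.0, 46.4, 2.9; 15.0: 50.0, 43.5, 5.8; 25.0: 47.2, 40.3, 10.2
- green (time / h: right-handed substrate / %, left-handed substrate / %, left-handed product / %): 2.00: 51.4, 49.9, 2.3; 3.00: 49.1, 46.9, 1.4; 5.00: 48.4, 44.5, 6.4; 8.00: 47.8, 35.4, 13.0; 10.0: 45.3, 31.7, 16.8; 15.0: 46.1, 24.8, 25.2; 25.0: 45.0, 17.8, 31.8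

(readings scatter by 1 percentage point)

- free catalyst is single-handed; left-handed substrate and right-handed substrate are mirror images of each other, charged as a racemate, each of them at the stated concentration
- the earlier runs were read with a standard deviation of 1 percentage point
- an excess is below zero if the other one leads

- which of the two ends with the higher excess of right-handed substrate over left-handed substrate among what is left of the two ("neither" if they lie within 2 percentage points) (theta / alpha / neither)
- excess of right-handed substrate over left-handed substrate among what is left of the two at the end, theta
- excess of right-handed substrate over left-handed substrate among what is left of the two at the end, alpha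

1. Read the left-handed substrate at 25.0 h: green gives 1.03, violet 0.216. This is the exposure, the natural log of left-handed substrate charged over left-handed substrate left.

2. Divide by precatalyst: green has less exposure per charge than violet, so take this as a reading that exposure grows more slowly than charge.

3. Bracket the exposure, assuming it rises with charge while exposure per charge falls. Theta holds more precatalyst than green, so on that assumption its exposure lies from 1.03 up to 1.18. Alpha's charge lies between violet's and green's, so on that assumption its exposure runs from 0.295 to 0.423.

4. Treat the right-handed loss as the correction. Left-handed exposure over right-handed exposure is the selectivity factor. Green's right-handed reading at 25.0 h, moved one standard deviation each way, gives an estimate of 8.08 to 12.4. Assuming both substrates share one catalyst, right-handed over left-handed left is exp(exposure times one minus the inverse factor), and the excess is that ratio minus one, over that ratio plus one.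

5. Pair low with low and high with high. My estimated bracket for theta runs from 42.4% to 49.5%, and for alpha from 12.9% to 19.2%. Commit to theta, whose floor stands above alpha's ceiling.

6. The forecast gives theta, with 46% and 18%, both inside these brackets, and says: “the active catalyst appears to scale linearly with charge”. My second step reads the exposure differently, as growing more slowly than charge.

The flask gives 42.8% for theta and 16.7% for alpha, so theta ends higher.

    2 free catalyst → spent catalyst A (k = 1880 M⁻¹ h⁻¹)
    reagent + free catalyst + right-handed substrate → free catalyst + right-handed product (k = 37000 M⁻² h⁻¹)
    reagent + free catalyst → spent catalyst B (k = 2.60 M⁻¹ h⁻¹)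
    precatalyst → free catalyst (k = 0.0769 h⁻¹)
    reagent + free catalyst + left-handed substrate → free catalyst + left-handed product (k = 2.18 × 10⁵ M⁻² h⁻¹)

Theta stands 0.40 percentage points above its floor. At 25.0 h theta keeps 33% of its left-handed substrate against 83% of its right-handed, an exposure of 1.11, inside its bracket. Alpha keeps 67% of its left-handed substrate, an exposure of 0.405, and with the left-handed over right-handed rate-constant ratio 5.89 as selectivity factor, that exposure gives an excess of 16.7%.

(The earlier runs and the new flask were generated by integration with made-up constants.)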